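Retrosynthesis: O1–C2 is cut first (phenol etherification with inversion), then ring A is taken apart at C4a–C8a, C5–C6 and C8–C8a into a siloxyalkyne and cyclobut-2-en-1-one. The siloxyalkyne is traced back through its C–O bond and its two alkyne carbons (from a C4–boron bond) and through the C4–naphthyl bond to an O-alkyl carbamate and a naphthylboronate.
Enabling feature: ring A (C4a, C5, C6, C7, C8, C8a) carries oxygen on C5 and C8a, the two carbons flanking C4a, and C4a bears the crowded diarylmethine C4. Such a 2-alkylresorcinol with two unlike oxygens (O1 in the pyran ring, free OH on C5) is what a vinylketene/ynol ether benzannulation delivers in one operation.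
Forward order: the naphthalene is joined to the C2–C3–C4 chain at C4 by lithiation–borylation, and boron is exchanged for a 1-bromovinyl group. Elimination, oxygenation and silylation in one flask give the siloxyalkyne, ring A is grown onto C4, and the pyran ring is closed last.
Stereochemistry: C2 comes from methyl (R)-3-hydroxybutanoate and is inverted to S in the Mitsunobu closure. C4 is set by (+)-sparteine in the lithiation–borylation and afterwards passes only through stereospecific or non-epimerising steps.

Key step: step 11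

Assumption: in step 6 the diamine, not the remote silyloxy centre, is taken to decide which α-hydrogen of 8 is removed (reagent control); in the fallbacks the ligand antipode is the one that a pilot run shows to give the configuration drawn.

Step 1
Reactants: 1 1,8-dimethoxynaphthalene
Product: 2 1-bromo-4,5-dimethoxynaphthalene
Conditions: NBS (1.0 equiv), MeCN, 0 °C to rt
Reagents that add atoms: N-bromosuccinimide, O=C1CCC(=O)N1Br
Why: Electrophilic aromatic bromination of this very electron-rich naphthalene should occur para to a methoxy group, and one equivalent of NBS at low temperature limits 4,5-dibromination.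

Step 2
Reactants: 2 1-bromo-4,5-dimethoxynaphthalene
Product: 4 2-(4,5-dimethoxynaphthalen-1-yl)-4,4,5,5-tetramethyl-1,3,2-dioxaborolane, via aryllithium 3 (not isolated)
Conditions: n-BuLi, THF, –78 °C; i-PrOBpin, –78 °C to rt; H2O
Reagents that add atoms: 2-isopropoxy-4,4,5,5-tetramethyl-1,3,2-dioxaborolane, CC(C)OB1OC(C)(C)C(C)(C)O1
Why: Bromine–lithium exchange is fast at –78 °C and the aryllithium is trapped at boron by the alkoxyboronate (borylation of an organolithium), the methoxy groups being inert to both reagents.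

Step 3
Reactants: 5 methyl (R)-3-hydroxybutanoate
Product: 6 methyl (R)-3-(tert-butyldimethylsilyloxy)butanoate
Conditions: TBSCl, imidazole, DMF, rt
Reagents that add atoms: tert-butyldimethylsilyl chloride, CC(C)(C)[Si](C)(C)Cl
Why: Imidazole-promoted O-silylation masks the secondary hydroxyl whose carbon later becomes C2 as a silyl ether robust enough for the organolithium steps, without touching the stereocentre.

Step 4
Reactants: 6 methyl (R)-3-(tert-butyldimethylsilyloxy)butanoate
Product: 7 (R)-3-(tert-butyldimethylsilyloxy)butan-1-ol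
Conditions: i-Bu2AlH (2.5 equiv), CH2Cl2, –78 to 0 °C; aq KNaC4H4O6 (potassium sodium tartrate)
Reagents that add atoms: none
Why: Hydride reduction of the ester gives the primary alcohol, the silyl ether and the β-stereocentre being unaffected.

Step 5
Reactants: 7 (R)-3-(tert-butyldimethylsilyloxy)butan-1-ol
Product: 8 (R)-3-(tert-butyldimethylsilyloxy)butyl N,N-diisopropylcarbamate
Conditions: i-Pr2NC(O)Cl, Et3N, CH2Cl2, reflux
Reagents that add atoms: N,N-diisopropylcarbamoyl chloride, CC(C)N(C(C)C)C(=O)Cl
Why: O-Carbamoylation of the primary alcohol installs the group that directs the α-lithiation and later serves as the leaving group.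

Step 6
Reactants: 8 (R)-3-(tert-butyldimethylsilyloxy)butyl N,N-diisopropylcarbamate and 4 2-(4,5-dimethoxynaphthalen-1-yl)-4,4,5,5-tetramethyl-1,3,2-dioxaborolane
Product: 11 2-[(1S,3R)-3-(tert-butyldimethylsilyloxy)-1-(4,5-dimethoxynaphthalen-1-yl)butyl]-4,4,5,5-tetramethyl-1,3,2-dioxaborolane, via lithiated carbamate 9 (not isolated), via boronate complex 10 (not isolated)
Conditions: 8 (1.3 equiv), s-BuLi, (+)-sparteine, Et2O, –78 °C; 4, –78 °C; then reflux; H2O
Reagents that add atoms: none
Why: Lithiation–borylation (1,2-metallate rearrangement of the Matteson type): s-BuLi/(+)-sparteine removes the pro-R α-hydrogen to give the configurationally stable (R)-lithiated carbamate 9, borylation by 4 proceeds with retention and the aryl group then migrates with inversion as the carbamate leaves antiperiplanar, so the future C4 is set as 1S by the diamine while the 3R carbinol centre is untouched.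

Step 7
Reactants: 11 2-[(1S,3R)-3-(tert-butyldimethylsilyloxy)-1-(4,5-dimethoxynaphthalen-1-yl)butyl]-4,4,5,5-tetramethyl-1,3,2-dioxaborolane
Product: 13 tert-butyl{[(2R,4S)-5-bromo-4-(4,5-dimethoxynaphthalen-1-yl)hex-5-en-2-yl]oxy}dimethylsilane, via bromovinylboronate complex 12 (not isolated)
Conditions: CH2=CHBr (3 equiv), LiN(i-Pr)2 (3 equiv, added last), THF, –78 °C; I2, MeOH, –78 °C; NaOMe, MeOH, –78 °C to rt; aq Na2S2O3
Reagents that add atoms: vinyl bromide, C=CBr
Why: Zweifel olefination with an α-halovinyl anion: 1-bromovinyllithium formed in situ adds to boron, iodination of the vinyl group triggers 1,2-migration of the benzylic carbon with retention of configuration, and methoxide-induced anti elimination of boron and iodide gives the 2-bromoalkene with the 4S centre intact.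

Step 8
Reactants: 13 tert-butyl{[(2R,4S)-5-bromo-4-(4,5-dimethoxynaphthalen-1-yl)hex-5-en-2-yl]oxy}dimethylsilane
Product: 16 tert-butyl{[(2R,4S)-4-(4,5-dimethoxynaphthalen-1-yl)-6-(triisopropylsilyloxy)hex-5-yn-2-yl]oxy}dimethylsilane, via lithium acetylide 14 (not isolated), via lithium ynolate 15 (not isolated)
Conditions: LiN(i-Pr)2 (2.2 equiv), THF, –78 to 0 °C; LiOOt-Bu (1.3 equiv, premade from t-BuOOH and LiN(SiMe3)2 in THF at –78 °C), –78 to 0 °C; i-Pr3SiOTf (1.5 equiv), –78 to 0 °C; aq NaHCO3; filtration through Et3N-deactivated silica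
Reagents that add atoms: tert-butyl hydroperoxide, CC(C)(C)OO; triisopropylsilyl trifluoromethanesulfonate, CC(C)[Si](OS(=O)(=O)C(F)(F)F)(C(C)C)C(C)C
Why: Anti E2 dehydrobromination of the 2-bromo-1-alkene by the amide base delivers the alkyne directly as lithium acetylide 14, whose charge shields the benzylic–propargylic centre from propargyl–allene isomerisation, and without intervening protonation 14 attacks the electrophilic peroxide oxygen of LiOOt-Bu (loss of LiOt-Bu) to give lithium ynolate 15, which the bulky silyl triflate captures on oxygen (base-mediated elimination with in-flask electrophilic trapping of the acetylide, then ynolate O-silylation).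

Step 9
Reactants: 17 3-oxocyclobutane-1-carboxylic acid
Product: 18 3-bromocyclobutan-1-one
Conditions: HgO, Br2, MgSO4, CH2Cl2, reflux
Reagents that add atoms: bromine, BrBr
Why: Hunsdiecker-type bromodecarboxylation (Cristol–Firth variant) converts the mercury carboxylate via an acyl hypobromite and loss of CO2 into the secondary bromide, the ketone being inert.

Step 10
Reactants: 18 3-bromocyclobutan-1-one
Product: 19 cyclobut-2-en-1-one
Conditions: n-Bu3N, rt; vacuum transfer into a –78 °C trap, used at once
Reagents that add atoms: none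
Why: Amine-mediated E1cB dehydrobromination β to the carbonyl gives the strained enone, which is separated from the ammonium salt by vacuum transfer because it polymerises on standing.

Step 11
Reactants: 16 tert-butyl{[(2R,4S)-4-(4,5-dimethoxynaphthalen-1-yl)-6-(triisopropylsilyloxy)hex-5-yn-2-yl]oxy}dimethylsilane and 19 cyclobut-2-en-1-one
Product: 24 2-[(1S,3R)-3-(tert-butyldimethylsilyloxy)-1-(4,5-dimethoxynaphthalen-1-yl)butyl]-3-(triisopropylsilyloxy)phenol, via vinylketene 20 (not isolated), via vinylcyclobutenone 21 (not isolated), via dienylketene 22 (not isolated), via cyclohexadienone 23 (not isolated)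
Conditions: 19 (3 equiv, added in portions), toluene, 80 °C then 110 °C, sealed tube
Reagents that add atoms: none
Why: Danheiser benzannulation: thermal 4π electrocyclic opening of 19 gives vinylketene 20, which adds to the ynol ether in a regioselective [2+2] cycloaddition (C4a–C8a and C5–C6 formed, a transient four-membered ring closed by ketene–alkyne cycloaddition) to give 21; reversible 4π opening of 21 gives dienylketene 22, and the isomer with the vinyl group cis to the ketene closes ring A by a thermally allowed disrotatory 6π electrocyclisation (C8–C8a), after which 23 tautomerises to phenol 24. The closest known reaction type is the benzannulation of cyclobutenones with triisopropylsiloxyalkynes to 2-substituted 3-siloxyphenols. No stereocentre is created that survives (the sp3 ring carbon of 21 is lost on ring opening), and the 1S and 3R centres are remote from the reacting π system and not enolisable under neutral heating. The step needs regioselectivity in the [2+2] event, and the polarisation of the siloxyalkyne secures it: its nucleophilic carbon, which carries the C4 side chain, bonds to the electrophilic ketene carbonyl carbon, so the side chain ends between the free hydroxyl (future O1) and the silyloxy group (future C5 oxygen). It also needs the ketenes to be captured by the alkyne alone, which is why the carbinol is silylated and why 19 is added in portions to keep ketene dimerisation and acylation of the product phenol low.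

Step 12
Reactants: 24 2-[(1S,3R)-3-(tert-butyldimethylsilyloxy)-1-(4,5-dimethoxynaphthalen-1-yl)butyl]-3-(triisopropylsilyloxy)phenol
Product: 25 2-[(1S,3R)-1-(4,5-dimethoxynaphthalen-1-yl)-3-hydroxybutyl]-3-(triisopropylsilyloxy)phenol
Conditions: camphorsulfonic acid (0.2 equiv), MeOH/CH2Cl2 (1:1), 0 °C to rt
Reagents that add atoms: none
Why: Acid-catalysed methanolysis removes the secondary alkyl silyl ether much faster than the aryl triisopropylsilyl ether (less basic oxygen, bulkier silicon), so the two phenolic oxygens stay differentiated and no stereocentre is affected.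

Step 13
Reactants: 25 2-[(1S,3R)-1-(4,5-dimethoxynaphthalen-1-yl)-3-hydroxybutyl]-3-(triisopropylsilyloxy)phenol
Product: 26 triisopropyl{[(2S,4S)-4-(4,5-dimethoxynaphthalen-1-yl)-2-methyl-3,4-dihydro-2H-chromen-5-yl]oxy}silane
Conditions: PPh3, DIAD, THF (0.02 M), 0 °C to rt
Reagents that add atoms: none
Why: Intramolecular Mitsunobu etherification: the free phenol displaces the oxyphosphonium of the secondary alcohol in a 6-exo-tet SN2 closure with inversion, converting the 3R carbinol into 2S and forming O1–C2 cis to the C4 naphthyl group.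

Step 14
Reactants: 26 triisopropyl{[(2S,4S)-4-(4,5-dimethoxynaphthalen-1-yl)-2-methyl-3,4-dihydro-2H-chromen-5-yl]oxy}silane
Product: 27 (2S,4S)-4-(4,5-dimethoxynaphthalen-1-yl)-2-methyl-3,4-dihydro-2H-chromen-5-ol (cladonaphchrom B)
Conditions: Bu4NF, AcOH, THF, 0 °C to rt
Reagents that add atoms: none
Why: Fluoride-mediated desilylation of the aryl silyl ether, buffered with acetic acid so that the electron-rich phenol stays protonated, should give the target with both stereocentres unchanged.

Compound list
1 | 1,8-dimethoxynaphthalene | COc1cccc2cccc(OC)c12 | starting material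
2 | 1-bromo-4,5-dimethoxynaphthalene | COc1cccc2c(Br)ccc(OC)c12 | intermediate
3 | (4,5-dimethoxynaphthalen-1-yl)lithium | [Li]c1ccc(OC)c2c(OC)cccc12 | intermediate
4 | 2-(4,5-dimethoxynaphthalen-1-yl)-4,4,5,5-tetramethyl-1,3,2-dioxaborolane | COc1cccc2c(B3OC(C)(C)C(C)(C)O3)ccc(OC)c12 | intermediate
5 | methyl (R)-3-hydroxybutanoate | COC(=O)C[C@@H](C)O | starting material
6 | methyl (R)-3-(tert-butyldimethylsilyloxy)butanoate | COC(=O)C[C@@H](C)O[Si](C)(C)C(C)(C)C | intermediate
7 | (R)-3-(tert-butyldimethylsilyloxy)butan-1-ol | OCC[C@@H](C)O[Si](C)(C)C(C)(C)C | intermediate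
8 | (R)-3-(tert-butyldimethylsilyloxy)butyl N,N-diisopropylcarbamate | CC(C)N(C(C)C)C(=O)OCC[C@@H](C)O[Si](C)(C)C(C)(C)C | intermediate
9 | (1R,3R)-3-(tert-butyldimethylsilyloxy)-1-lithiobutyl N,N-diisopropylcarbamate, held as its (+)-sparteine complex | CC(C)N(C(C)C)C(=O)O[C@H]([Li])C[C@@H](C)O[Si](C)(C)C(C)(C)C | intermediate
10 | lithium boronate complex of 9 with 4 (boron on the (1R) carbon, retention) | [Li+].CC(C)N(C(C)C)C(=O)O[C@H]([B-]1(OC(C)(C)C(C)(C)O1)c1ccc(OC)c2c(OC)cccc12)C[C@@H](C)O[Si](C)(C)C(C)(C)C | intermediate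
11 | 2-[(1S,3R)-3-(tert-butyldimethylsilyloxy)-1-(4,5-dimethoxynaphthalen-1-yl)butyl]-4,4,5,5-tetramethyl-1,3,2-dioxaborolane | COc1cccc2c([C@H](C[C@@H](C)O[Si](C)(C)C(C)(C)C)B3OC(C)(C)C(C)(C)O3)ccc(OC)c12 | intermediate
12 | lithium (1-bromovinyl)boronate complex of 11 (configuration as in 11) | [Li+].COc1cccc2c([C@H](C[C@@H](C)O[Si](C)(C)C(C)(C)C)[B-]3(OC(C)(C)C(C)(C)O3)C(Br)=C)ccc(OC)c12 | intermediate
13 | tert-butyl{[(2R,4S)-5-bromo-4-(4,5-dimethoxynaphthalen-1-yl)hex-5-en-2-yl]oxy}dimethylsilane | COc1cccc2c([C@H](C[C@@H](C)O[Si](C)(C)C(C)(C)C)C(Br)=C)ccc(OC)c12 | intermediate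
14 | [(3R,5R)-5-(tert-butyldimethylsilyloxy)-3-(4,5-dimethoxynaphthalen-1-yl)hex-1-yn-1-yl]lithium (lithium acetylide; same spatial arrangement at both centres as in 13) | COc1cccc2c([C@H](C[C@@H](C)O[Si](C)(C)C(C)(C)C)C#C[Li])ccc(OC)c12 | intermediate
15 | lithium (3S,5R)-5-(tert-butyldimethylsilyloxy)-3-(4,5-dimethoxynaphthalen-1-yl)hex-1-yn-1-olate (lithium ynolate; same spatial arrangement at both centres as in 13) | COc1cccc2c([C@H](C[C@@H](C)O[Si](C)(C)C(C)(C)C)C#CO[Li])ccc(OC)c12 | intermediate
16 | tert-butyl{[(2R,4S)-4-(4,5-dimethoxynaphthalen-1-yl)-6-(triisopropylsilyloxy)hex-5-yn-2-yl]oxy}dimethylsilane | COc1cccc2c([C@H](C[C@@H](C)O[Si](C)(C)C(C)(C)C)C#CO[Si](C(C)C)(C(C)C)C(C)C)ccc(OC)c12 | intermediate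
17 | 3-oxocyclobutane-1-carboxylic acid | O=C1CC(C(=O)O)C1 | starting material
18 | 3-bromocyclobutan-1-one | O=C1CC(Br)C1 | intermediate
19 | cyclobut-2-en-1-one | O=C1C=CC1 | intermediate
20 | buta-1,3-dien-1-one (vinylketene) | C=CC=C=O | intermediate
21 | 2-[(1S,3R)-3-(tert-butyldimethylsilyloxy)-1-(4,5-dimethoxynaphthalen-1-yl)butyl]-3-(triisopropylsilyloxy)-4-vinylcyclobut-2-en-1-one (both epimers at the ring sp3 carbon) | COc1cccc2c([C@H](C[C@@H](C)O[Si](C)(C)C(C)(C)C)C3=C(O[Si](C(C)C)(C(C)C)C(C)C)C(C=C)C3=O)ccc(OC)c12 | intermediate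
22 | dienylketene from 21: 2-substituted 3-(triisopropylsilyloxy)hexa-1,3,5-trien-1-one, vinyl cis to the ketene-bearing carbon | COc1cccc2c([C@H](C[C@@H](C)O[Si](C)(C)C(C)(C)C)C(=C=O)/C(O[Si](C(C)C)(C(C)C)C(C)C)=C\C=C)ccc(OC)c12 | intermediate
23 | 2-[(1S,3R)-3-(tert-butyldimethylsilyloxy)-1-(4,5-dimethoxynaphthalen-1-yl)butyl]-3-(triisopropylsilyloxy)cyclohexa-2,4-dien-1-one | COc1cccc2c([C@H](C[C@@H](C)O[Si](C)(C)C(C)(C)C)C3=C(O[Si](C(C)C)(C(C)C)C(C)C)C=CCC3=O)ccc(OC)c12 | intermediate
24 | 2-[(1S,3R)-3-(tert-butyldimethylsilyloxy)-1-(4,5-dimethoxynaphthalen-1-yl)butyl]-3-(triisopropylsilyloxy)phenol | COc1cccc2c([C@H](C[C@@H](C)O[Si](C)(C)C(C)(C)C)c3c(O)cccc3O[Si](C(C)C)(C(C)C)C(C)C)ccc(OC)c12 | intermediate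
25 | 2-[(1S,3R)-1-(4,5-dimethoxynaphthalen-1-yl)-3-hydroxybutyl]-3-(triisopropylsilyloxy)phenol | COc1cccc2c([C@H](C[C@@H](C)O)c3c(O)cccc3O[Si](C(C)C)(C(C)C)C(C)C)ccc(OC)c12 | intermediate
26 | triisopropyl{[(2S,4S)-4-(4,5-dimethoxynaphthalen-1-yl)-2-methyl-3,4-dihydro-2H-chromen-5-yl]oxy}silane | COc1cccc2c([C@@H]3C[C@H](C)Oc4cccc(O[Si](C(C)C)(C(C)C)C(C)C)c43)ccc(OC)c12 | intermediate
27 | (2S,4S)-4-(4,5-dimethoxynaphthalen-1-yl)-2-methyl-3,4-dihydro-2H-chromen-5-ol (cladonaphchrom B) | COc1cccc2c([C@@H]3C[C@H](C)Oc4cccc(O)c43)ccc(OC)c12 | target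

Total step count: 14.
Longest linear sequence: 10 steps (5 to 27 through steps 3, 4, 5, 6, 7, 8, 11, 12, 13 and 14).

Steps most likely to fail

Step 11. Cyclobutenone and vinylketene 20 may oligomerise faster than 20 is captured by the hindered ynol ether, the cascade may stall at 21, or the product phenol may be acylated by surplus ketene. The fallback sets out from 16 and returns at 24. The same vinylketene is generated photochemically instead of thermally, by Wolff rearrangement of 1-diazobut-3-en-2-one F1, made from but-3-en-2-one by detrifluoroacetylative diazo transfer (LiN(SiMe3)2, CF3CO2CH2CF3, then MsN3, Et3N). Irradiation of F1 with 16 in 1,2-dichloroethane at room temperature keeps the ketene concentration low and avoids handling cyclobutenone, and warming to 80 °C then carries 21 on to 24.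

Step 7. Iodine may attack the electron-rich benzylic C–B bond or the naphthalene ring in place of the bromovinyl group, or 1-bromovinyllithium may decompose before the hindered boron captures it, so that the boron handle is lost without C–C bond formation. The fallback sets out from 6 and 2 and returns at 14, the acetylide that forms in the flask in step 8. It makes the C4–naphthyl bond on a chain that already holds the alkyne, by a stereoconvergent nickel-catalysed Negishi arylation. Ester 6 is reduced with i-Bu2AlH at –78 °C to (R)-3-(tert-butyldimethylsilyloxy)butanal F2, to which LiC≡CSiMe3 adds to give (5R)-5-(tert-butyldimethylsilyloxy)-1-(trimethylsilyl)hex-1-yn-3-ol F3 as both C3 epimers, and PPh3/CBr4 converts this alcohol into [(5R)-3-bromo-5-(tert-butyldimethylsilyloxy)hex-1-yn-1-yl]trimethylsilane F4. Bromide 2 is lithiated as in step 2 to 3, which is quenched with B(OMe)3 and aqueous acid to (4,5-dimethoxynaphthalen-1-yl)boronic acid F5, and Et2Zn turns this acid into ethyl(4,5-dimethoxynaphthalen-1-yl)zinc F6. Coupling of F4 with F6 under NiCl2(MeOCH2CH2OMe) and an indanyl-pybox ligand in 1,2-dimethoxyethane at –20 °C lets both bromide epimers converge through a propargylic radical on tert-butyl{[(2R,4S)-4-(4,5-dimethoxynaphthalen-1-yl)-6-(trimethylsilyl)hex-5-yn-2-yl]oxy}dimethylsilane F7. K2CO3 in MeOH removes the C-silyl group to give tert-butyl{[(2R,4R)-4-(4,5-dimethoxynaphthalen-1-yl)hex-5-yn-2-yl]oxy}dimethylsilane F8, and LiN(SiMe3)2 in THF at –78 °C deprotonates F8 to 14, which is oxygenated with LiOOt-Bu and silylated with i-Pr3SiOTf as in step 8. The peri-flanked arylzinc is a demanding partner for this coupling, which is why the sequence is held in reserve.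

Step 6. The α-lithiation may be slow or unselective against the existing centre, the silyl group may migrate from oxygen to the carbanion (1,4-silyl shift), or the ate complex of the peri-hindered boronate may revert before the aryl group migrates. The fallback sets out from 2 and returns at 11. It makes the benzylic C–B bond by catalytic asymmetric hydroboration. Heck coupling of 2 (Pd(OAc)2, P(o-tol)3, Et3N, DMF, 100 °C) with (R)-tert-butyl(but-3-en-2-yloxy)dimethylsilane F9, obtained from (R)-but-3-en-2-ol and TBSCl, gives tert-butyl{[(2R,3E)-4-(4,5-dimethoxynaphthalen-1-yl)but-3-en-2-yl]oxy}dimethylsilane F10. Copper hydride catalysis (CuCl, NaOt-Bu, DTBM-Segphos, pinacolborane) then places boron on the benzylic carbon under ligand control and gives 11.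

Further compounds
F1 | step 11 | 1-diazobut-3-en-2-one | C=CC(=O)C=[N+]=[N-]
F2 | step 7 | (R)-3-(tert-butyldimethylsilyloxy)butanal | O=CC[C@@H](C)O[Si](C)(C)C(C)(C)C
F3 | step 7 | (5R)-5-(tert-butyldimethylsilyloxy)-1-(trimethylsilyl)hex-1-yn-3-ol | C[Si](C)(C)C#CC(O)C[C@@H](C)O[Si](C)(C)C(C)(C)C
F4 | step 7 | [(5R)-3-bromo-5-(tert-butyldimethylsilyloxy)hex-1-yn-1-yl]trimethylsilane | C[Si](C)(C)C#CC(Br)C[C@@H](C)O[Si](C)(C)C(C)(C)C
F5 | step 7 | (4,5-dimethoxynaphthalen-1-yl)boronic acid | COc1cccc2c(B(O)O)ccc(OC)c12
F6 | step 7 | ethyl(4,5-dimethoxynaphthalen-1-yl)zinc | CC[Zn]c1ccc(OC)c2c(OC)cccc12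
F7 | step 7 | tert-butyl{[(2R,4S)-4-(4,5-dimethoxynaphthalen-1-yl)-6-(trimethylsilyl)hex-5-yn-2-yl]oxy}dimethylsilane | COc1cccc2c([C@H](C[C@@H](C)O[Si](C)(C)C(C)(C)C)C#C[Si](C)(C)C)ccc(OC)c12
F8 | step 7 | tert-butyl{[(2R,4R)-4-(4,5-dimethoxynaphthalen-1-yl)hex-5-yn-2-yl]oxy}dimethylsilane | COc1cccc2c([C@H](C[C@@H](C)O[Si](C)(C)C(C)(C)C)C#C)ccc(OC)c12
F9 | step 6 | (R)-tert-butyl(but-3-en-2-yloxy)dimethylsilane | C=C[C@@H](C)O[Si](C)(C)C(C)(C)C
F10 | step 6 | tert-butyl{[(2R,3E)-4-(4,5-dimethoxynaphthalen-1-yl)but-3-en-2-yl]oxy}dimethylsilane | COc1cccc2c(/C=C/[C@@H](C)O[Si](C)(C)C(C)(C)C)ccc(OC)c12
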